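**Retrosynthetic overview**
- The prenyl group at C6 is put on last, by reductive allylation of the ring A 5,8-quinone with a prenylstannane; this returns the 5,8-hydroquinone of the target without a separate reduction.
- The quinone comes from the 5-hydroxy-7-methoxyisoflavone by para-selective C8–O bond formation (photooxygenation of the peri-phenolate); this is the key step and is new.
- The 5-hydroxy-7-methoxyisoflavone comes from the 5,7-dihydroxyisoflavone by O7-methylation.
- The 5,7-dihydroxyisoflavone comes from phloroglucinol, 2,4,5-trimethoxyphenylacetic acid and one carbon from DMF.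
- Ring order: rings A and B are bought; ring C (the pyranone) is closed in step 1 through the O1–C2 bond; no other ring is formed.

Assumption: the target has no stereocenter and no stereogenic double bond, so no stereocontrol is needed; 2-(2,4,5-trimethoxyphenyl)acetic acid and tributyl(3-methylbut-2-en-1-yl)stannane are taken as catalogue chemicals.

**Step 1**
Reactants: 1 phloroglucinol (benzene-1,3,5-triol); 2 2-(2,4,5-trimethoxyphenyl)acetic acid
Product: 5 5,7-dihydroxy-3-(2,4,5-trimethoxyphenyl)-4H-chromen-4-one, via deoxybenzoin 3 (not isolated), via enaminone 4 (not isolated)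
Conditions: BF3·OEt2 (neat, Lewis acid and solvent), 85 °C; then DMF, MsCl, 70 °C, one pot
Reagents that add atoms: N,N-dimethylformamide (CN(C)C=O)
Why: BF3-promoted Friedel–Crafts C-acylation of the symmetrical, highly nucleophilic phloroglucinol by the arylacetic acid gives deoxybenzoin 3, the DMF/MsCl Vilsmeier-type reagent formylates its activated methylene to enaminone 4, and an ortho-hydroxyl closes ring C by addition–elimination at the aminomethylene carbon (O1–C2 bond, loss of dimethylamine), which is the established one-pot deoxybenzoin route to isoflavones; no stereocenter is formed.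

**Step 2**
Reactants: 5 5,7-dihydroxy-3-(2,4,5-trimethoxyphenyl)-4H-chromen-4-one
Product: 6 5-hydroxy-7-methoxy-3-(2,4,5-trimethoxyphenyl)-4H-chromen-4-one
Conditions: MeI (1.05 equiv), K2CO3 (1.1 equiv), acetone, 40 °C
Reagents that add atoms: iodomethane (CI)
Why: Williamson O-methylation, in which the acidic 7-hydroxyl (para to the carbonyl) is deprotonated and alkylated while the 5-hydroxyl stays locked in a hydrogen bond to the C4 carbonyl, as in the standard conversion of 5,7-dihydroxy(iso)flavones into their 7-methyl ethers.

**Step 3**
Reactants: 6 5-hydroxy-7-methoxy-3-(2,4,5-trimethoxyphenyl)-4H-chromen-4-one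
Product: 8 7-methoxy-3-(2,4,5-trimethoxyphenyl)-4H-chromene-4,5,8-trione, via hydroperoxy dienone 7 (not isolated)
Conditions: O2 (1 atm), 5,10,15,20-tetraphenylporphyrin (1 mol%), 2-tert-butyl-1,1,3,3-tetramethylguanidine (0.3 equiv), CH2Cl2 (0.02 M), white LEDs, −20 °C
Reagents that add atoms: dioxygen (O=O)
Why: Proposed new method: the hindered guanidine converts the chelated 5-hydroxyl into a ring A phenolate whose electron density is highest at C8 (para to the phenolate oxygen, ortho to both the ring oxygen and the 7-methoxy group), singlet oxygen made by the porphyrin sensitiser adds there to give the para-hydroperoxy dienone 7, and base-induced loss of water across the H–C8–O–OH unit (Kornblum–DeLaMare type) gives quinone 8 and returns the base, so the C8–O bond is made with O2 as the only stoichiometric reagent while the methoxylated ring B and the vinylogous-ester C2=C3 bond, which are poor singlet-oxygen acceptors, are left alone; the closest known reaction type is the dye-sensitised photooxygenation of 1-naphthols and para-unsubstituted phenols to 1,4-quinones (for example juglone from 1,5-dihydroxynaphthalene), which has not been shown on a peri-hydroxy chromone.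

**Step 4**
Reactants: 8 7-methoxy-3-(2,4,5-trimethoxyphenyl)-4H-chromene-4,5,8-trione; 9 tributyl(3-methylbut-2-en-1-yl)stannane (1.2 equiv)
Product: 12 5,8-dihydroxy-7-methoxy-6-(3-methylbut-2-en-1-yl)-3-(2,4,5-trimethoxyphenyl)-4H-chromen-4-one, via tertiary quinol 10 (not isolated), via dienone tautomer 11 (not isolated)
Conditions: BF3·OEt2 (Lewis acid promoter), CH2Cl2, −78 to −30 °C, Ar; then H2O
Reagents that add atoms: none
Why: Lewis-acid-promoted allylation of a quinone by an allylstannane (Naruta-type reductive prenylation, the reaction used for coenzyme Q1 and plastoquinone-1), in which the stannane γ-carbon adds to the more electrophilic C8 carbonyl of BF3-activated 8 (the C5 carbonyl is a doubly vinylogous ester) to give quinol 10, a [3,3] shift (Cope type) moves the allyl unit to C6, the only unsubstituted quinone carbon, with normal prenyl connectivity, and enolisation of dienone 11 re-aromatises ring A to the 5,8-hydroquinone; 10 and 11 are racemic and transient and the product has no stereocenter.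

**Compound list**
1 | phloroglucinol (benzene-1,3,5-triol) | Oc1cc(O)cc(O)c1 | starting material
2 | 2-(2,4,5-trimethoxyphenyl)acetic acid | COc1cc(OC)c(CC(=O)O)cc1OC | starting material
3 | 1-(2,4,6-trihydroxyphenyl)-2-(2,4,5-trimethoxyphenyl)ethan-1-one (deoxybenzoin, not isolated) | COc1cc(OC)c(CC(=O)c2c(O)cc(O)cc2O)cc1OC | intermediate
4 | 3-(dimethylamino)-1-(2,4,6-trihydroxyphenyl)-2-(2,4,5-trimethoxyphenyl)prop-2-en-1-one (enaminone, not isolated, alkene geometry irrelevant) | COc1cc(OC)c(C(=CN(C)C)C(=O)c2c(O)cc(O)cc2O)cc1OC | intermediate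
5 | 5,7-dihydroxy-3-(2,4,5-trimethoxyphenyl)-4H-chromen-4-one | COc1cc(OC)c(-c2coc3cc(O)cc(O)c3c2=O)cc1OC | intermediate
6 | 5-hydroxy-7-methoxy-3-(2,4,5-trimethoxyphenyl)-4H-chromen-4-one | COc1cc(OC)c(-c2coc3cc(OC)cc(O)c3c2=O)cc1OC | intermediate
7 | 8-hydroperoxy-7-methoxy-3-(2,4,5-trimethoxyphenyl)-8H-chromene-4,5-dione (racemic, not isolated) | COc1cc(OC)c(C2=COC3=C(C2=O)C(=O)C=C(OC)C3OO)cc1OC | intermediate
8 | 7-methoxy-3-(2,4,5-trimethoxyphenyl)-4H-chromene-4,5,8-trione (ring A 5,8-quinone) | COc1cc(OC)c(C2=COC3=C(C2=O)C(=O)C=C(OC)C3=O)cc1OC | intermediate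
9 | tributyl(3-methylbut-2-en-1-yl)stannane (prenyltributylstannane) | CCCC[Sn](CCCC)(CCCC)CC=C(C)C | starting material
10 | 8-hydroxy-7-methoxy-8-(2-methylbut-3-en-2-yl)-3-(2,4,5-trimethoxyphenyl)-8H-chromene-4,5-dione (racemic, present as its tin- or boron-bound alkoxide, not isolated) | COc1cc(OC)c(C2=COC3=C(C2=O)C(=O)C=C(OC)C3(O)C(C)(C)C=C)cc1OC | intermediate
11 | 8-hydroxy-7-methoxy-6-(3-methylbut-2-en-1-yl)-3-(2,4,5-trimethoxyphenyl)-6H-chromene-4,5-dione (racemic keto tautomer of 12, not isolated) | COc1cc(OC)c(C2=COC3=C(C2=O)C(=O)C(CC=C(C)C)C(OC)=C3O)cc1OC | intermediate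
12 | 5,8-dihydroxy-7-methoxy-6-(3-methylbut-2-en-1-yl)-3-(2,4,5-trimethoxyphenyl)-4H-chromen-4-one (achiral) | COc1cc(OC)c(-c2coc3c(O)c(OC)c(CC=C(C)C)c(O)c3c2=O)cc1OC | target

**Totals**
Total step count: 4. Longest linear sequence: 4 steps (1 → 5 → 6 → 8 → 12).

**Three steps most likely to fail**

Step 3 (the proposed new photooxygenation) is the most likely to fail. Possible failures are oxygenation at C6 (ortho) instead of C8, C-addition of the phenolate of 6 to quinone 8 already formed (hence high dilution, low temperature and substoichiometric base), hydrolysis of the 7-methoxy vinylogous ester by the water released, and slow reaction of the electron-poor chelated phenolate. The fallback uses known chemistry and sets out from 6. Elbs persulfate oxidation (K2S2O8, aqueous KOH/pyridine, 0 °C to room temperature), in which the phenolate para-carbon displaces sulfate from the peroxide oxygen, gives potassium 5-hydroxy-7-methoxy-4-oxo-3-(2,4,5-trimethoxyphenyl)-4H-chromen-8-yl sulfate F1. Hydrolysis of the sulfate ester (2 M HCl, 90 °C, under N2) gives 5,8-dihydroxy-7-methoxy-3-(2,4,5-trimethoxyphenyl)-4H-chromen-4-one F2. Dehydrogenation of this hydroquinone with Ag2O (MgSO4, THF, room temperature) gives quinone 8, where the fallback comes back to the route. This is the classical nuclear oxidation of 5-hydroxy-7-methoxy(iso)flavones; the yield is modest but the para selectivity is dependable.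

Step 4 is the second risk. The stannane may attack at C7 with loss of methoxide or add at the C5 carbonyl, product hydroquinone may exchange redox state with unreacted 8, and the new prenyl group may cyclise onto the 5-hydroxyl to a chroman if the BF3 mixture warms above about −30 °C. The fallback sets out from 8 and replaces the polar carbonyl-addition and sigmatropic-shift pathway by a radical substitution. 4-Methylpent-3-enoic acid F3 is decarboxylated with AgNO3 (0.2 equiv) and (NH4)2S2O8 in MeCN/H2O at 65 °C (Jacobsen–Torssell alkylation), and the prenyl radical adds through its unhindered CH2 terminus to the only C–H position of the quinone. This gives 7-methoxy-6-(3-methylbut-2-en-1-yl)-3-(2,4,5-trimethoxyphenyl)-4H-chromene-4,5,8-trione F4. Reduction of this prenylquinone with Na2S2O4 (EtOAc/H2O, room temperature) gives the target 12, where the fallback comes back to the route. The persulfate should be added slowly to spare ring B.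

Step 1 is the third risk. Hot BF3·OEt2 may partly demethylate or self-condense the electron-rich arylacetic acid, and formylation of a crude, boron-bound deoxybenzoin may be incomplete. The fallback sets out from 1 and makes the ketone by a Houben–Hoesch reaction. Phloroglucinol and 2-(2,4,5-trimethoxyphenyl)acetonitrile F5 (ZnCl2, HCl gas, Et2O, 0 °C) give 1-(2,4,6-trihydroxyphenyl)-2-(2,4,5-trimethoxyphenyl)ethan-1-iminium chloride F6. Hydrolysis in refluxing water gives deoxybenzoin 3, which is now isolated and crystallised; the fallback comes back to the route at 3. Pure 3 is then closed to 5 with BF3·OEt2, DMF and MsCl as in the second half of step 1.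

**Further compounds**
F1 | step 3 | potassium 5-hydroxy-7-methoxy-4-oxo-3-(2,4,5-trimethoxyphenyl)-4H-chromen-8-yl sulfate | COc1cc(OC)c(-c2coc3c(OS(=O)(=O)[O-])c(OC)cc(O)c3c2=O)cc1OC.[K+]
F2 | step 3 | 5,8-dihydroxy-7-methoxy-3-(2,4,5-trimethoxyphenyl)-4H-chromen-4-one | COc1cc(OC)c(-c2coc3c(O)c(OC)cc(O)c3c2=O)cc1OC
F3 | step 4 | 4-methylpent-3-enoic acid | CC(C)=CCC(=O)O
F4 | step 4 | 7-methoxy-6-(3-methylbut-2-en-1-yl)-3-(2,4,5-trimethoxyphenyl)-4H-chromene-4,5,8-trione | COc1cc(OC)c(C2=COC3=C(C2=O)C(=O)C(CC=C(C)C)=C(OC)C3=O)cc1OC
F5 | step 1 | 2-(2,4,5-trimethoxyphenyl)acetonitrile | COc1cc(OC)c(CC#N)cc1OC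
F6 | step 1 | 1-(2,4,6-trihydroxyphenyl)-2-(2,4,5-trimethoxyphenyl)ethan-1-iminium chloride | COc1cc(OC)c(CC(=[NH2+])c2c(O)cc(O)cc2O)cc1OC.[Cl-]
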